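**Retrosynthetic overview**
1. Strategic feature: on the cyclohexane ring the quaternary oxirane carbon C1 (bearing C7H2OBz) and the neighbouring acetoxy carbon C2 carry cis oxygens. Both are carbonyl carbons of an open chain, so C1–C2 is a pinacol bond; the C6 oxygen, trans to O1, becomes the leaving group for the oxirane.
2. 20 ⇐ epoxy triol 19 (benzoylation of O7) ⇐ tribenzyl epoxide 18 ⇐ C6 mesylate 17 (O1 displaces the mesylate with inversion at C6; the oxirane is the second ring formed).
3. 17 ⇐ cis-diol 13 (desilylate, acetylate O2 and O3, remove PMB) ⇐ keto-aldehyde 12 by SmI2 pinacol closure of C1–C2 (the cyclohexane is the first ring formed).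
4. 12 ⇐ lactol 6 + vinylmagnesium bromide 7 (C3 set by chelation), silylation of the allylic hydroxyl, oxidation of the old ring-oxygen carbinol, alkene cleavage; C4, C5, C6 are C2, C3, C4 of D-galactose.
5. 6 ⇐ phenyl 1-thio-β-D-galactopyranoside 1 via 4,6-arylidene acetal, benzylation and reductive opening to the 4-O-PMB ether.

Key step: step 10

Assumption: phenyl 1-thio-β-D-galactopyranoside, the commercial anomerically protected form of D-galactose, is taken as the starting material.
Conventions: carbocycle locants are C1 (quaternary, bears C7), C2 and C3 (acetoxy carbons), C4 and C5 (carbinols), C6. β is the ring face of the C1 oxygen, α the opposite face. Bn = benzyl, PMB = 4-methoxybenzyl, TBS = tert-butyldimethylsilyl.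

**Route**

Step 1
Reactants: 1 phenyl 1-thio-β-D-galactopyranoside
Product: 2 phenyl 4,6-O-(4-methoxybenzylidene)-1-thio-β-D-galactopyranoside (aryl equatorial on the cis-fused dioxane)
Conditions: 4-MeOC6H4CH(OMe)2, CSA (cat.), MeCN, rt
Reagents that add atoms: 4-methoxybenzaldehyde dimethyl acetal, COc1ccc(C(OC)OC)cc1
Why: Acid-catalysed transacetalisation should give the thermodynamically preferred six-membered 4,6-arylidene acetal, leaving O2 and O3 free.

Step 2
Reactants: 2 phenyl 4,6-O-(4-methoxybenzylidene)-1-thio-β-D-galactopyranoside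
Product: 3 phenyl 2,3-di-O-benzyl-4,6-O-(4-methoxybenzylidene)-1-thio-β-D-galactopyranoside
Conditions: NaH, BnBr, DMF, 0 °C to rt
Reagents that add atoms: benzyl bromide, BrCc1ccccc1
Why: Williamson etherification of the two remaining secondary hydroxyls; acetal and thioglycoside are stable to base.

Step 3
Reactants: 3 phenyl 2,3-di-O-benzyl-4,6-O-(4-methoxybenzylidene)-1-thio-β-D-galactopyranoside
Product: 4 phenyl 2,3-di-O-benzyl-4-O-(4-methoxybenzyl)-1-thio-β-D-galactopyranoside (6-OH free)
Conditions: BH3·THF, TMSOTf (cat.), CH2Cl2, 0 °C to rt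
Reagents that add atoms: none
Why: Regioselective reductive acetal opening: the Lewis acid activates the less hindered O6, the C–O6 bond breaks, and hydride delivery to the oxocarbenium ion leaves the PMB ether on the axial O4.

Step 4
Reactants: 4 phenyl 2,3-di-O-benzyl-4-O-(4-methoxybenzyl)-1-thio-β-D-galactopyranoside
Product: 5 phenyl 2,3,6-tri-O-benzyl-4-O-(4-methoxybenzyl)-1-thio-β-D-galactopyranoside
Conditions: NaH, BnBr, DMF, 0 °C to rt
Reagents that add atoms: benzyl bromide, BrCc1ccccc1
Why: Williamson etherification of the primary hydroxyl installs the future C7 benzyl ether.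

Step 5
Reactants: 5 phenyl 2,3,6-tri-O-benzyl-4-O-(4-methoxybenzyl)-1-thio-β-D-galactopyranoside
Product: 6 2,3,6-tri-O-benzyl-4-O-(4-methoxybenzyl)-D-galactopyranose (α/β lactol)
Conditions: NBS, acetone/H2O (9:1), −15 °C
Reagents that add atoms: water, O
Why: Thioglycoside hydrolysis by bromonium activation of sulfur and capture of the oxocarbenium ion by water; the sulfide reacts far faster than the PMB ring at low temperature.

Step 6
Reactants: 6 2,3,6-tri-O-benzyl-4-O-(4-methoxybenzyl)-D-galactopyranose; 7 vinylmagnesium bromide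
Product: 8 4,5,8-tri-O-benzyl-1,2-dideoxy-6-O-(4-methoxybenzyl)-D-glycero-L-gluco-oct-1-enitol (3,7-diol; C3–OH threo to C4–OBn)
Conditions: 7 (excess), THF, 0 °C to rt; aq. NH4Cl
Reagents that add atoms: none
Why: Grignard addition to the open hydroxy-aldehyde form of the lactol; magnesium chelation between the aldehyde oxygen and the α-benzyloxy group (Cram chelate) should favour the 3,4-threo allylic alcohol that becomes C3, with the minor erythro epimer removed by chromatography.

Step 7
Reactants: 8 the oct-1-enitol 3,7-diol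
Product: 9 3-O-TBS ether of 8 (7-OH free)
Conditions: TBSCl (1.1 equiv), imidazole, DMF, 0 °C
Reagents that add atoms: tert-butyldimethylsilyl chloride, CC(C)(C)[Si](C)(C)Cl
Why: Kinetic mono-silylation; the allylic hydroxyl, next to a flat vinyl group and with one β-alkoxy substituent, is expected to be more accessible and more nucleophilic than the C7 hydroxyl, which sits between two alkoxy-bearing carbons.

Step 8
Reactants: 9 the 3-O-TBS-7-hydroxy octenitol
Product: 10 4,5,8-tri-O-benzyl-3-O-TBS-1,2-dideoxy-6-O-PMB-L-gluco-oct-1-en-7-ulose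
Conditions: Dess–Martin periodinane, CH2Cl2, 0 °C to rt
Reagents that add atoms: none
Why: Dess–Martin oxidation of the only free secondary alcohol under near-neutral conditions, which should not epimerise the α-alkoxy centre or touch the silyl and PMB ethers.

Step 9
Reactants: 10 the oct-1-en-7-ulose
Product: 12 3,4,7-tri-O-benzyl-2-O-TBS-5-O-PMB-L-gluco-heptos-6-ulose (C1 aldehyde, C6 ketone; galactose C1–C6 = C2–C7), via 1,2-diol 11 (not isolated)
Conditions: OsO4 (cat.), NaIO4, 2,6-lutidine, dioxane/H2O (3:1), rt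
Reagents that add atoms: osmium tetroxide, O=[Os](=O)(=O)=O; sodium periodate, [Na+].[O-]I(=O)(=O)=O
Why: Lemieux–Johnson oxidation: dihydroxylation of the only alkene and periodate cleavage of the diol give the aldehyde without exposing the electron-rich PMB ring to ozone, and lutidine limits epimerisation α to the aldehyde.

Step 10
Reactants: 12 the keto-aldehyde
Product: 13 1-C-(benzyloxymethyl)cyclohexane-1β,2β-diol with 3α-OTBS, 4β-OBn, 5α-OBn and axial 6α-OPMB
Conditions: SmI2 (3 equiv), t-BuOH (3 equiv), THF, −78 °C to rt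
Reagents that add atoms: none
Why: Single-electron transfer from divalent samarium to the C2 aldehyde gives a ketyl bound to trivalent samarium, which adds to the samarium-coordinated C1 ketone to form C1–C2, and tert-butanol protonates the diolate. The closest known reaction type is the SmI2-mediated intramolecular pinacol coupling of carbohydrate-derived 1,6-dicarbonyl compounds to cyclitol cis-diols. The cyclohexane closes in a 6-exo-trig sense through a chair-like transition state that copies the galactopyranose chair: the C3, C4 and C5 alkoxy groups and CH2OBn are equatorial and C6–OPMB is axial. C1 and C2 are set together: the samarium bridge between the two oxygens enforces the cis-diol, and repulsion between each samarium-bound oxygen and its α-alkoxy neighbour (C3–OTBS for C2, C6–OPMB for C1) places both new oxygens on the β face. The step needs cis selectivity, anti selectivity to both flanking ethers, and ring closure faster than reductive loss of an α-alkoxy group. Both flanking ethers lie on the α face so their preferences reinforce each other, and low temperature with tert-butanol as the only proton source keeps C–O cleavage and simple reduction slow.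

Step 11
Reactants: 13 the silylated cis-diol
Product: 14 1β,2β,3α-triol (4β,5α-OBn, 6α-OPMB, CH2OBn)
Conditions: TBAF, THF, 0 °C to rt
Reagents that add atoms: none
Why: Fluoride-driven cleavage of the secondary silyl ether frees O3 next to O2 so that both can be acetylated in one operation.

Step 12
Reactants: 14 the triol
Product: 15 2β,3α-diacetate with free tertiary 1β-OH
Conditions: Ac2O, pyridine, DMAP (cat.), 0 °C to rt
Reagents that add atoms: acetic anhydride, CC(=O)OC(C)=O
Why: Acylation esterifies the two secondary hydroxyls, while the tertiary C1 hydroxyl flanked by three substituents is too hindered to react under these conditions.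

Step 13
Reactants: 15 the diacetate
Product: 16 1β,6α-diol 2,3-diacetate (C6–OH axial)
Conditions: DDQ, CH2Cl2/pH 7 buffer (10:1), 0 °C
Reagents that add atoms: none
Why: Oxidative PMB ether cleavage (hydride abstraction, then hydrolysis of the oxocarbenium ion); benzyl ethers and acetates are inert, and the trans-diaxial C1 hydroxyl cannot trap the cation as a cyclic acetal.

Step 14
Reactants: 16 the 1β,6α-diol
Product: 17 6α-mesylate (1β-OH free)
Conditions: MsCl, Et3N, CH2Cl2, 0 °C
Reagents that add atoms: methanesulfonyl chloride, CS(=O)(=O)Cl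
Why: Sulfonylation via sulfene reaches the hindered secondary hydroxyl, and the tertiary hydroxyl is not expected to react at 0 °C.

Step 15
Reactants: 17 the hydroxy mesylate
Product: 18 1β,6β-epoxide with 2β,3α-OAc, 4β,5α-OBn and CH2OBn
Conditions: NaH, THF, 0 °C to rt
Reagents that add atoms: none
Why: Intramolecular Williamson reaction (3-exo-tet): the axial C1 alkoxide is antiperiplanar to the axial C6 mesylate and displaces it with inversion at C6; acetyl shuttling among O1, O2 and O3 is reversible and every isomer returns through the C1 alkoxide to the same epoxide.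

Step 16
Reactants: 18 the tribenzyl epoxide
Product: 19 1β,6β-epoxy-2β,3α-diacetoxy-4β,5α-diol with free C7 hydroxyl
Conditions: H2 (1 atm), Pd/C, EtOAc, rt
Reagents that add atoms: none
Why: Hydrogenolysis of the three benzyl ethers in a neutral aprotic solvent; the epoxide is neither benzylic nor allylic and the acetates are inert.

Step 17
Reactants: 19 the epoxy triol
Product: 20 CNP0171674.1
Conditions: BzCl (1.05 equiv), 2,4,6-collidine, CH2Cl2, −40 °C
Reagents that add atoms: benzoyl chloride, O=C(Cl)c1ccccc1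
Why: Regioselective esterification under kinetic control: one equivalent of acyl chloride with a hindered pyridine base at low temperature should select the primary C7 hydroxyl over the two secondary ring hydroxyls.

**Compound list**
1 | phenyl 1-thio-β-D-galactopyranoside | OC[C@H]1O[C@@H](Sc2ccccc2)[C@H](O)[C@@H](O)[C@H]1O | starting material
2 | phenyl 4,6-O-(4-methoxybenzylidene)-1-thio-β-D-galactopyranoside | COc1ccc(cc1)[C@H]1OC[C@H]2O[C@@H](Sc3ccccc3)[C@H](O)[C@@H](O)[C@H]2O1 | intermediate
3 | phenyl 2,3-di-O-benzyl-4,6-O-(4-methoxybenzylidene)-1-thio-β-D-galactopyranoside | COc1ccc(cc1)[C@H]1OC[C@H]2O[C@@H](Sc3ccccc3)[C@H](OCc3ccccc3)[C@@H](OCc3ccccc3)[C@H]2O1 | intermediate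
4 | phenyl 2,3-di-O-benzyl-4-O-(4-methoxybenzyl)-1-thio-β-D-galactopyranoside | OC[C@H]1O[C@@H](Sc2ccccc2)[C@H](OCc2ccccc2)[C@@H](OCc2ccccc2)[C@H]1OCc1ccc(OC)cc1 | intermediate
5 | phenyl 2,3,6-tri-O-benzyl-4-O-(4-methoxybenzyl)-1-thio-β-D-galactopyranoside | c1ccccc1COC[C@H]1O[C@@H](Sc2ccccc2)[C@H](OCc2ccccc2)[C@@H](OCc2ccccc2)[C@H]1OCc1ccc(OC)cc1 | intermediate
6 | 2,3,6-tri-O-benzyl-4-O-(4-methoxybenzyl)-D-galactopyranose (anomeric mixture) | c1ccccc1COC[C@H]1OC(O)[C@H](OCc2ccccc2)[C@@H](OCc2ccccc2)[C@H]1OCc1ccc(OC)cc1 | intermediate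
7 | vinylmagnesium bromide | C=C[Mg]Br | starting material
8 | 4,5,8-tri-O-benzyl-1,2-dideoxy-6-O-(4-methoxybenzyl)-D-glycero-L-gluco-oct-1-enitol | C=C[C@@H](O)[C@H](OCc1ccccc1)[C@@H](OCc1ccccc1)[C@@H](OCc1ccc(OC)cc1)[C@H](O)COCc1ccccc1 | intermediate
9 | 3-O-TBS ether of 8 (7-OH free) | C=C[C@@H](O[Si](C)(C)C(C)(C)C)[C@H](OCc1ccccc1)[C@@H](OCc1ccccc1)[C@@H](OCc1ccc(OC)cc1)[C@H](O)COCc1ccccc1 | intermediate
10 | 4,5,8-tri-O-benzyl-3-O-TBS-1,2-dideoxy-6-O-PMB-L-gluco-oct-1-en-7-ulose | C=C[C@@H](O[Si](C)(C)C(C)(C)C)[C@H](OCc1ccccc1)[C@@H](OCc1ccccc1)[C@@H](OCc1ccc(OC)cc1)C(=O)COCc1ccccc1 | intermediate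
11 | 1,2-diol from dihydroxylation of 10 (C2 epimers, not isolated) | OCC(O)[C@@H](O[Si](C)(C)C(C)(C)C)[C@H](OCc1ccccc1)[C@@H](OCc1ccccc1)[C@@H](OCc1ccc(OC)cc1)C(=O)COCc1ccccc1 | intermediate
12 | 3,4,7-tri-O-benzyl-2-O-TBS-5-O-PMB-L-gluco-heptos-6-ulose | O=C[C@@H](O[Si](C)(C)C(C)(C)C)[C@H](OCc1ccccc1)[C@@H](OCc1ccccc1)[C@@H](OCc1ccc(OC)cc1)C(=O)COCc1ccccc1 | intermediate
13 | 1-C-(benzyloxymethyl)cyclohexane-1β,2β-diol, 3α-OTBS, 4β-OBn, 5α-OBn, 6α-OPMB | CC(C)(C)[Si](C)(C)O[C@H]1[C@H](OCc2ccccc2)[C@@H](OCc2ccccc2)[C@@H](OCc2ccc(OC)cc2)[C@@](O)(COCc2ccccc2)[C@@H]1O | intermediate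
14 | 1β,2β,3α-triol, 4β,5α-OBn, 6α-OPMB, 1-CH2OBn | O[C@H]1[C@H](OCc2ccccc2)[C@@H](OCc2ccccc2)[C@@H](OCc2ccc(OC)cc2)[C@@](O)(COCc2ccccc2)[C@@H]1O | intermediate
15 | 2β,3α-diacetate of 14 (1β-OH free) | CC(=O)O[C@H]1[C@H](OCc2ccccc2)[C@@H](OCc2ccccc2)[C@@H](OCc2ccc(OC)cc2)[C@@](O)(COCc2ccccc2)[C@@H]1OC(C)=O | intermediate
16 | 1β,6α-diol 2β,3α-diacetate, 4β,5α-OBn, 1-CH2OBn | CC(=O)O[C@H]1[C@H](OCc2ccccc2)[C@@H](OCc2ccccc2)[C@@H](O)[C@@](O)(COCc2ccccc2)[C@@H]1OC(C)=O | intermediate
17 | 6α-mesylate of 16 | CC(=O)O[C@H]1[C@H](OCc2ccccc2)[C@@H](OCc2ccccc2)[C@@H](OS(C)(=O)=O)[C@@](O)(COCc2ccccc2)[C@@H]1OC(C)=O | intermediate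
18 | 1β,6β-epoxide, 2β,3α-OAc, 4β,5α-OBn, 1-CH2OBn | CC(=O)O[C@H]1[C@H](OCc3ccccc3)[C@@H](OCc3ccccc3)[C@@H]2O[C@]2(COCc3ccccc3)[C@@H]1OC(C)=O | intermediate
19 | 1β,6β-epoxide, 2β,3α-OAc, 4β,5α-OH, 1-CH2OH | CC(=O)O[C@H]1[C@H](O)[C@@H](O)[C@@H]2O[C@]2(CO)[C@@H]1OC(C)=O | intermediate
20 | CNP0171674.1: (2β,3α-diacetoxy-4β,5α-dihydroxy-1β,6β-epoxycyclohexyl)methyl benzoate | CC(=O)O[C@H]1[C@H](O)[C@@H](O)[C@@H]2O[C@]2(COC(=O)c2ccccc2)[C@@H]1OC(C)=O | target

**Step count**
Total: 17 steps. Longest linear sequence: 17 steps (1 to 20).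

**Steps most likely to fail**

Step 10 (pinacol closure). Reductive loss of an α-alkoxy group from the ketyl, simple carbonyl reduction, or cyclisation with poor facial control could erode the yield of the β cis-diol. The fallback sets out from ketone 10. Wittig methylenation (Ph3P=CH2, THF, −78 to 0 °C) gives the 7-methylidene 1,7-diene F1. Ring-closing metathesis with second-generation Grubbs catalyst (toluene, 60 °C) closes the C1=C2 cyclohexene F2 with loss of ethene. Dihydroxylation (OsO4 cat., NMO, acetone/H2O) should add both oxygens from the β face, anti to the two allylic α-oxygens at C3 and C6, and comes back to the route at diol 13.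

Step 7 (mono-silylation). Poor site-selectivity between the two secondary hydroxyls would give the regioisomeric and bis-silyl ethers. The fallback sets out from lactol 6 and differentiates the oxygens at the alditol stage. NaBH4 reduction gives the galactitol 1,5-diol F3, and TESCl/imidazole gives the bis(triethylsilyl) ether F4. Swern conditions oxidise the primary silyl ether directly to the 5-O-triethylsilyl aldehyde F5 while the secondary silyl ether stays. Addition of vinylmagnesium bromide 7 after precomplexation with MgBr2·OEt2 (CH2Cl2, −78 °C) gives the threo allylic alcohol F6. TBSOTf/2,6-lutidine gives the mixed bis-silyl ether F7, and PPTS in MeOH removes only the triethylsilyl group, returning to alcohol 9.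

Step 17 (benzoylation). Acylation of a secondary hydroxyl or acetyl migration from O3 to O4 would give mixed esters. The fallback sets out from triol 19 and uses a Mitsunobu esterification with benzoic acid (PPh3, DIAD, THF, 0 °C). Only the primary C7 carbinol is activated as its oxyphosphonium ion and benzoate displaces it, so the ester is formed by C–O substitution instead of O-acylation. It comes back directly at target 20 and makes no new compound (F0).

**Further compounds**
F1 | step 10 | 4,5,8-tri-O-benzyl-3-O-TBS-6-O-PMB-7-methylidene-1,2,7-trideoxy-L-gluco-oct-1-enitol (1,7-diene) | C=C[C@@H](O[Si](C)(C)C(C)(C)C)[C@H](OCc1ccccc1)[C@@H](OCc1ccccc1)[C@@H](OCc1ccc(OC)cc1)C(=C)COCc1ccccc1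
F2 | step 10 | 1-(benzyloxymethyl)cyclohex-1-ene with 3α-OTBS, 4β-OBn, 5α-OBn, 6α-OPMB | CC(C)(C)[Si](C)(C)O[C@H]1[C@H](OCc2ccccc2)[C@@H](OCc2ccccc2)[C@@H](OCc2ccc(OC)cc2)C(COCc2ccccc2)=C1
F3 | step 7 | 2,3,6-tri-O-benzyl-4-O-(4-methoxybenzyl)-D-galactitol | OC[C@H](OCc1ccccc1)[C@@H](OCc1ccccc1)[C@@H](OCc1ccc(OC)cc1)[C@H](O)COCc1ccccc1
F4 | step 7 | 1,5-bis-O-triethylsilyl ether of F3 | CC[Si](CC)(CC)OC[C@H](OCc1ccccc1)[C@@H](OCc1ccccc1)[C@@H](OCc1ccc(OC)cc1)[C@H](O[Si](CC)(CC)CC)COCc1ccccc1
F5 | step 7 | 2,3,6-tri-O-benzyl-4-O-PMB-5-O-triethylsilyl-aldehydo-D-galactose | O=C[C@H](OCc1ccccc1)[C@@H](OCc1ccccc1)[C@@H](OCc1ccc(OC)cc1)[C@H](O[Si](CC)(CC)CC)COCc1ccccc1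
F6 | step 7 | 7-O-triethylsilyl ether of diol 8 (3-OH free) | C=C[C@@H](O)[C@H](OCc1ccccc1)[C@@H](OCc1ccccc1)[C@@H](OCc1ccc(OC)cc1)[C@H](O[Si](CC)(CC)CC)COCc1ccccc1
F7 | step 7 | 3-O-TBS-7-O-triethylsilyl ether of diol 8 | C=C[C@@H](O[Si](C)(C)C(C)(C)C)[C@H](OCc1ccccc1)[C@@H](OCc1ccccc1)[C@@H](OCc1ccc(OC)cc1)[C@H](O[Si](CC)(CC)CC)COCc1ccccc1
F0 | step 17 | none | none
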